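The constants stand for no real mixture; what happens was integrated by code.

I start from a small charge of racemic substrate, with partner at 2.20 equiv, in flasks that differ by temperature.

common to all: left-handed substrate 16 mM; partner 2.20 equiv; right-handed substrate 16 mM; time 12 h
- grey: temperature 5 °C
- blue: temperature −25 °C
- teal: temperature −10 °C

    partner + left-handed substrate → left-handed product (k1 = 7.5 M⁻¹ h⁻¹, Ea1 = 50.0 kJ mol⁻¹)
    partner + right-handed substrate → right-handed product (k2 = 0.064 M⁻¹ h⁻¹, Ea2 = 57.0 kJ mol⁻¹)
    left-handed substrate ⇌ achiral form (K3 = 1.2, k3 = 12 h⁻¹, Ea3 = 70.0 kJ mol⁻¹, ΔH3 = −90.0 kJ mol⁻¹)
    right-handed substrate ⇌ achiral form (K3 = 1.2, k3 = 12 h⁻¹, Ea3 = 70.0 kJ mol⁻¹, ΔH3 = −90.0 kJ mol⁻¹)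
    achiral form → waste (k5 = 3.0 h⁻¹, Ea5 = 80.0 kJ mol⁻¹)
    left-handed product ⇌ right-handed product (k6 = 0.16 h⁻¹, Ea6 = 94.0 kJ mol⁻¹)
    (constants at 5 °C)

- partner is single-handed; left-handed substrate and right-handed substrate are mirror images of each other, charged as a racemate, each of them at the stated concentration
- the list of constants is for 5 °C, to be carried to other temperatures by the activation energies and enthalpies
- an excess is the difference of the two amounts in percent of their sum
- an excess is below zero if the other one leads
- the handed part of partner does not stay in what it makes, so the products of the two hands are mirror images too

- the best flask by excess of left-handed product over right-handed product; "all alike" if 1.5 percentage points covers them all (grey / blue / teal / all alike)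
- excess of left-handed product over right-handed product at the end, grey
- excess of left-handed product over right-handed product at the end, blue
- excess of left-handed product over right-handed product at the end, teal

How much of the charge can become product? In grey, partner pulls left-handed substrate at 0.264 h⁻¹, a pseudo-first-order constant, while the step to the achiral form runs at 12 h⁻¹. That step runs back as well, so these two constants give no share of the charge. The amount is not asked, though, and partner multiplies both hands alike, so it cancels from the ratio of the two products.

What excess does product have at birth? At the start the ratio of the two rates is the selectivity factor, 117 in grey; carried by the activation energies it is 169 in blue and 139 in teal. The birth excess, the factor less one over the factor plus one, is 98.3% in grey, 98.8% in blue and 98.6% in teal. Grey and blue differ by 0.50 percentage points.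

What survives? Each product turns into the other with the same constant, so their difference decays first-order at twice that constant. In closed form, the fraction of an excess that remains after a time is the exponential of minus twice the constant times the time. In blue the relaxation half-life is 12.3 d, long against 12 h, and the constant carried to that temperature by its activation energy gives 97.2%: this is the keeping factor. Grey keeps 2.15% and teal 68.5%.

Birth excess times keeping factor, with the whole run charged to the product, gives 2.11% for grey, 96.1% for blue and 67.5% for teal, so I pick blue.

The forecast names blue, with 2.7% for grey, 96.5% for blue and 71.5% for teal, on the ground that “the product forms early and then sits exposed to racemisation for nearly the whole run”. Its teal figure stands above mine.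

The simulation gives 2.90% for grey, 96.7% for blue and 71.7% for teal, and the best flask is blue. The blue figure of the forecast would fail with a later reading: at 35.7 h the blue excess has moved by 5 points. Blue left until 50 h is the same flask with a longer exposure, so its keeping factor is 88.8%, and with the birth excess that makes 87.8%. That flask reads 88.7%.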